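**Retrosynthetic overview**
1. The 1,2-dioxane is the last ring formed: O2–C3 bond by 6-exo SN2 attack (inversion) of a C6 tertiary hydroperoxide on a C3 mesylate in the fully assembled chain.
2. C8–C9 is cut by a Keck radical allylation: primary iodide (left fragment, C1–C8) plus a 2-substituted allylstannane that already carries the carbocycle (right fragment, C9–C18).
3. Left fragment: p-cresol is dearomatised with singlet oxygen to a mirror-symmetric 4-peroxy ketone. An enzymatic Baeyer–Villiger oxidation breaks the symmetry and fixes the quaternary peroxide carbon (key step). The lactone is opened by a propanoate enolate and a ketoreductase sets C2/C3.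
4. Right fragment: the cyclohexane ring is bought (β-cyclocitral). Sharpless epoxidation sets the carbinol carbon, epoxide-to-allylic-alcohol isomerisation gives the exocyclic methylene, and a spiro-epoxide is opened by an allyl anion from a symmetric isobutene bis-stannane.
5. Ring order: carbocycle (purchased), spiro-epoxide (temporary), 1,2-dioxane (last).

Notation: chain atoms are numbered as in the dodecanoate (C1 ester carbon, C3 and C6 the dioxane carbons, C10 the central methylidene carbon). The target descriptors read from the SMILES are 2R (propanoate), 3S,6R (dioxane) and 1R (cyclohexanol).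
Assumption: the Baeyer–Villiger monooxygenase and the ketoreductase are chosen by screening known enantiocomplementary enzyme panels for the stereochemical sense stated.

**Route**

Step 1
Reactants: 1 p-cresol (4-methylphenol)
Product: 2 4-hydroperoxy-4-methylcyclohexa-2,5-dien-1-one
Conditions: KHSO5 (as 2KHSO5·KHSO4·K2SO4), NaHCO3, MeCN/H2O, rt
Reagents that add atoms: potassium peroxymonosulfate, [K+].[O-]S(=O)(=O)OO
Why: Dearomatising oxygenation: singlet oxygen released from the caroate adds to the para carbon of the phenol to give the known mirror-symmetric p-peroxyquinol, which installs the tertiary C–OO bond of the target before any stereocentre exists.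

Step 2
Reactants: 2 p-peroxyquinol
Product: 3 4-[(2-methoxypropan-2-yl)peroxy]-4-methylcyclohexa-2,5-dien-1-one
Conditions: 2-methoxypropene, pyridinium p-toluenesulfonate (cat.), CH2Cl2, 0 °C
Reagents that add atoms: 2-methoxypropene, COC(C)=C
Why: Acid-catalysed addition of the hydroperoxide to the enol ether (peroxyketal protection) gives a peroxide that tolerates base, enolates, enzymes and radicals and is removed later with dilute acid.

Step 3
Reactants: 3 protected peroxy dienone
Product: 4 4-[(2-methoxypropan-2-yl)peroxy]-4-methylcyclohexan-1-one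
Conditions: 2-nitrobenzenesulfonohydrazide, Et3N, CH2Cl2, rt
Reagents that add atoms: none
Why: Diimide reduction (concerted syn transfer of H2) saturates both electron-poor C=C bonds without touching the O–O bond or the ketone, leaving a ketone whose mirror plane passes through C1 and C4.

Step 4
Reactants: 4 symmetric peroxy ketone
Product: 5 (5S)-5-[(2-methoxypropan-2-yl)peroxy]-5-methyloxepan-2-one
Conditions: cyclohexanone-monooxygenase-type Baeyer–Villiger monooxygenase (phosphite dehydrogenase fusion), NADP+ (cat.), Na2HPO3, air, Tris buffer pH 8, 25 °C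
Reagents that add atoms: dioxygen, O=O
Why: Enzymatic Baeyer–Villiger oxidation used as a desymmetrisation (the key step): the chiral active site lets only one of the two enantiotopic α-CH2 groups migrate, so the previously non-stereogenic peroxide carbon becomes the (5S) quaternary centre (C6 of the target), and since CHMO- and CPMO-type enzymes give opposite lactone enantiomers from 4,4-disubstituted cyclohexanones the required sense is reached by choice of enzyme.

Step 5
Reactants: 5 (5S)-peroxy lactone; 6 methyl propanoate
Product: 8 methyl (6S)-8-hydroxy-6-[(2-methoxypropan-2-yl)peroxy]-2,6-dimethyl-3-oxooctanoate, via lithium 1-methoxyprop-1-en-1-olate 7 (not isolated)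
Conditions: LiN(iPr)2 (2.2 equiv), 6 (2.2 equiv), THF, −78 °C; then 5, −78 → −40 °C; aqueous work-up
Reagents that add atoms: none
Why: Crossed Claisen acylation: the ester enolate adds to the lactone carbonyl and the tetrahedral intermediate opens to the β-keto ester (held as its enolate by the second equivalent) and the C8 alkoxide, while the di-tertiary peroxyketal is too hindered to react with the enolate at −78 °C; C2 forms as interconverting epimers that step 6 resolves.

Step 6
Reactants: 8 β-keto ester
Product: 9 methyl (2R,3R,6S)-3,8-dihydroxy-6-[(2-methoxypropan-2-yl)peroxy]-2,6-dimethyloctanoate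
Conditions: ketoreductase (anti-(2R,3R)-selective), NADP+ (cat.), iPrOH, phosphate buffer pH 7, 30 °C
Reagents that add atoms: none
Why: Ketoreductase dynamic kinetic resolution: the α-methyl β-keto ester epimerises at C2 through its enol faster than it is reduced, and an anti-selective enzyme delivers hydride to one carbonyl face of the (2R) epimer only, setting C2 (R) and C3 (R) together while C6 and the peroxyketal are untouched.

Step 7
Reactants: 9 anti-dihydroxy ester
Product: 11 methyl (2R,3R,6S)-8-iodo-3-(methanesulfonyloxy)-6-[(2-methoxypropan-2-yl)peroxy]-2,6-dimethyloctanoate, via bis-mesylate 10 (not isolated)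
Conditions: MsCl, Et3N, CH2Cl2, −20 °C; then NaI, acetone, 35 °C
Reagents that add atoms: methanesulfonyl chloride, CS(=O)(=O)Cl; sodium iodide, [Na+].[I-]
Why: Sulfonylation of both hydroxyls followed by Finkelstein SN2 exchange, which occurs only at the unhindered primary mesylate because the secondary one is β-branched and flanked by the ester, so C3 keeps its (R) configuration and its leaving group.

Step 8
Reactants: 12 β-cyclocitral (2,6,6-trimethylcyclohex-1-ene-1-carbaldehyde)
Product: 13 β-cyclogeraniol ((2,6,6-trimethylcyclohex-1-en-1-yl)methanol)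
Conditions: NaBH4, MeOH, 0 °C
Reagents that add atoms: none
Why: Hydride 1,2-reduction of the hindered enal gives the allylic alcohol needed for hydroxyl-directed epoxidation.

Step 9
Reactants: 13 β-cyclogeraniol
Product: 14 [(1S,6S)-2,2,6-trimethyl-7-oxabicyclo[4.1.0]heptan-1-yl]methanol
Conditions: Ti(OiPr)4 (cat.), L-(+)-diethyl tartrate (cat.), tBuOOH, 4 Å molecular sieves, CH2Cl2, −20 °C
Reagents that add atoms: tert-butyl hydroperoxide, CC(C)(C)OO
Why: Sharpless asymmetric epoxidation: the titanium–tartrate complex binds the allylic alcohol and delivers oxygen to one face of the tetrasubstituted alkene, L-(+)-tartrate giving the (1S,6S) epoxide in direct analogy to (2S,3S)-epoxygeraniol and so fixing the future carbinol carbon.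

Step 10
Reactants: 14 epoxy alcohol
Product: 15 (1R)-1-(hydroxymethyl)-2,2-dimethyl-6-methylidenecyclohexan-1-ol
Conditions: Et2Al(NC9H18) (diethylaluminium 2,2,6,6-tetramethylpiperidide, from Et2AlCl and LiNC9H18), toluene, 0 °C → rt
Reagents that add atoms: none
Why: Yamamoto-type aluminium amide isomerisation of an epoxide to an allylic alcohol (syn β-elimination): the only removable β-hydrogens are on the C6 side and the unhindered methyl is preferred over the ring CH2, so the C6–O bond breaks, the exocyclic methylene forms and the C1–O bond keeps its configuration.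

Step 11
Reactants: 15 ene-diol
Product: 17 (3R)-4,4-dimethyl-8-methylidene-1-oxaspiro[2.5]octane, via primary tosylate 16 (not isolated)
Conditions: NaH (2.2 equiv), 1-(p-toluenesulfonyl)imidazole, THF, 0 °C → rt
Reagents that add atoms: none
Why: Selective sulfonylation of the primary alkoxide followed by intramolecular Williamson (3-exo-tet) closure by the tertiary alkoxide, which leaves the C–O bond of the stereocentre untouched.

Step 12
Reactants: 18 3-chloro-2-(chloromethyl)prop-1-ene
Product: 19 (2-methylidenepropane-1,3-diyl)bis(tributylstannane)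
Conditions: Bu3SnH, LiN(iPr)2, THF, 0 °C; then 18, −78 °C → rt
Reagents that add atoms: tributyltin hydride, CCCC[SnH](CCCC)CCCC
Why: Nucleophilic substitution (SN2 or SN2′, same product) of both allylic chlorides by the stannyl anion gives the symmetric bis-allylstannane linchpin.

Step 13
Reactants: 19 bis-allylstannane; 17 spiro-epoxide
Product: 21 (1R)-2,2-dimethyl-6-methylidene-1-{3-[(tributylstannyl)methyl]but-3-en-1-yl}cyclohexan-1-ol, via stannylated allyllithium 20 (not isolated)
Conditions: MeLi (1 equiv per 19), THF, −78 °C; then 17, −78 → 0 °C; aqueous work-up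
Reagents that add atoms: none
Why: Tin–lithium exchange on one of the two equivalent arms gives an allyllithium that still carries the other CH2SnBu3 group and opens the epoxide by SN2 at its CH2 terminus (both allyl termini give the same product), so the carbinol configuration is retained.

Step 14
Reactants: 11 iodo mesylate; 21 allylstannane (1.5 equiv, excess recovered)
Product: 22 methyl (2R,3R,6R)-12-[(1R)-1-hydroxy-2,2-dimethyl-6-methylidenecyclohexyl]-3-(methanesulfonyloxy)-6-[(2-methoxypropan-2-yl)peroxy]-2,6-dimethyl-10-methylidenedodecanoate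
Conditions: 2,2′-azobis(isobutyronitrile) (cat.), benzene (1 M), 80 °C
Reagents that add atoms: none
Why: Keck radical allylation (SH2′ chain): Bu3Sn• abstracts iodine, the primary C8 radical adds to the =CH2 terminus of the allylstannane and β-scission of the C–Sn bond creates the C10 methylidene and returns Bu3Sn•, under neutral conditions that spare the peroxyketal, mesylate, ester and tertiary allylic alcohol and touch no stereocentre (the C6 descriptor changes from S to R only because the CIP priorities change).

Step 15
Reactants: 22 coupled mesylate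
Product: 24 methyl (2R)-2-[(3S,6R)-6-{6-[(1R)-1-hydroxy-2,2-dimethyl-6-methylidenecyclohexyl]-4-methylidenehexyl}-6-methyl-1,2-dioxan-3-yl]propanoate (target CNP0185522.3), via tertiary hydroperoxide 23 (not isolated)
Conditions: AcOH/THF/H2O, rt; then Cs2CO3, DMF, 0 °C → rt
Reagents that add atoms: none
Why: Mild acid hydrolysis of the peroxyketal frees the tertiary hydroperoxide, whose caesium salt (weak base, strong α-effect nucleophile) closes the ring by 6-exo-tet SN2 displacement of the C3 mesylate with inversion, turning (3R) into the (3S) centre of the target while C2, C6 and the carbinol carbon are untouched.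

**Compound list**
1 | p-cresol (4-methylphenol) | Cc1ccc(O)cc1 | starting material
2 | 4-hydroperoxy-4-methylcyclohexa-2,5-dien-1-one | CC1(OO)C=CC(=O)C=C1 | intermediate
3 | 4-[(2-methoxypropan-2-yl)peroxy]-4-methylcyclohexa-2,5-dien-1-one | COC(C)(C)OOC1(C)C=CC(=O)C=C1 | intermediate
4 | 4-[(2-methoxypropan-2-yl)peroxy]-4-methylcyclohexan-1-one | COC(C)(C)OOC1(C)CCC(=O)CC1 | intermediate
5 | (5S)-5-[(2-methoxypropan-2-yl)peroxy]-5-methyloxepan-2-one | O=C1CC[C@](C)(OOC(C)(C)OC)CCO1 | intermediate
6 | methyl propanoate | CCC(=O)OC | starting material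
7 | lithium 1-methoxyprop-1-en-1-olate (lithium enolate of 6) | [Li+].[O-]C(OC)=CC | intermediate (not isolated)
8 | methyl (6S)-8-hydroxy-6-[(2-methoxypropan-2-yl)peroxy]-2,6-dimethyl-3-oxooctanoate (interconverting C2 epimers) | COC(=O)C(C)C(=O)CC[C@](C)(OOC(C)(C)OC)CCO | intermediate
9 | methyl (2R,3R,6S)-3,8-dihydroxy-6-[(2-methoxypropan-2-yl)peroxy]-2,6-dimethyloctanoate | COC(=O)[C@H](C)[C@H](O)CC[C@](C)(OOC(C)(C)OC)CCO | intermediate
10 | methyl (2R,3R,6S)-3,8-bis(methanesulfonyloxy)-6-[(2-methoxypropan-2-yl)peroxy]-2,6-dimethyloctanoate | COC(=O)[C@H](C)[C@H](OS(C)(=O)=O)CC[C@](C)(OOC(C)(C)OC)CCOS(C)(=O)=O | intermediate (not isolated)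
11 | methyl (2R,3R,6S)-8-iodo-3-(methanesulfonyloxy)-6-[(2-methoxypropan-2-yl)peroxy]-2,6-dimethyloctanoate | COC(=O)[C@H](C)[C@H](OS(C)(=O)=O)CC[C@](C)(OOC(C)(C)OC)CCI | intermediate
12 | β-cyclocitral (2,6,6-trimethylcyclohex-1-ene-1-carbaldehyde) | CC1=C(C=O)C(C)(C)CCC1 | starting material
13 | β-cyclogeraniol ((2,6,6-trimethylcyclohex-1-en-1-yl)methanol) | CC1=C(CO)C(C)(C)CCC1 | intermediate
14 | [(1S,6S)-2,2,6-trimethyl-7-oxabicyclo[4.1.0]heptan-1-yl]methanol | OC[C@]12O[C@@]1(C)CCCC2(C)C | intermediate
15 | (1R)-1-(hydroxymethyl)-2,2-dimethyl-6-methylidenecyclohexan-1-ol | OC[C@]1(O)C(=C)CCCC1(C)C | intermediate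
16 | [(1R)-1-hydroxy-2,2-dimethyl-6-methylidenecyclohexyl]methyl 4-methylbenzenesulfonate | Cc1ccc(cc1)S(=O)(=O)OC[C@]1(O)C(=C)CCCC1(C)C | intermediate (not isolated)
17 | (3R)-4,4-dimethyl-8-methylidene-1-oxaspiro[2.5]octane | C1O[C@]12C(=C)CCCC2(C)C | intermediate
18 | 3-chloro-2-(chloromethyl)prop-1-ene | C=C(CCl)CCl | starting material
19 | (2-methylidenepropane-1,3-diyl)bis(tributylstannane) | C=C(C[Sn](CCCC)(CCCC)CCCC)C[Sn](CCCC)(CCCC)CCCC | intermediate
20 | {2-[(tributylstannyl)methyl]prop-2-en-1-yl}lithium | [Li]CC(=C)C[Sn](CCCC)(CCCC)CCCC | intermediate (not isolated)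
21 | (1R)-2,2-dimethyl-6-methylidene-1-{3-[(tributylstannyl)methyl]but-3-en-1-yl}cyclohexan-1-ol | CCCC[Sn](CCCC)(CCCC)CC(=C)CC[C@]1(O)C(=C)CCCC1(C)C | intermediate
22 | methyl (2R,3R,6R)-12-[(1R)-1-hydroxy-2,2-dimethyl-6-methylidenecyclohexyl]-3-(methanesulfonyloxy)-6-[(2-methoxypropan-2-yl)peroxy]-2,6-dimethyl-10-methylidenedodecanoate | COC(=O)[C@H](C)[C@H](OS(C)(=O)=O)CC[C@](C)(OOC(C)(C)OC)CCCC(=C)CC[C@]1(O)C(=C)CCCC1(C)C | intermediate
23 | methyl (2R,3R,6R)-6-hydroperoxy-12-[(1R)-1-hydroxy-2,2-dimethyl-6-methylidenecyclohexyl]-3-(methanesulfonyloxy)-2,6-dimethyl-10-methylidenedodecanoate | COC(=O)[C@H](C)[C@H](OS(C)(=O)=O)CC[C@](C)(OO)CCCC(=C)CC[C@]1(O)C(=C)CCCC1(C)C | intermediate (not isolated)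
24 | methyl (2R)-2-[(3S,6R)-6-{6-[(1R)-1-hydroxy-2,2-dimethyl-6-methylidenecyclohexyl]-4-methylidenehexyl}-6-methyl-1,2-dioxan-3-yl]propanoate | C=C(CCC[C@]1(C)CC[C@@H]([C@@H](C)C(=O)OC)OO1)CC[C@]1(O)C(=C)CCCC1(C)C | target

**Step count and risks**
Total step count: 15. Longest linear sequence: 9 steps (steps 1–7, 14, 15, from p-cresol).

Steps most likely to fail:

Step 15 (ring closure). The mesylate is β to the ester, so base-induced E1cB loss of the mesylate can outrun the SN2 closure at a β-branched secondary carbon. Fallback: close the ring by conjugate addition instead. Setting out from 22, DBU deliberately eliminates the mesylate to the enoate methyl (2E,6R)-12-[(1R)-1-hydroxy-2,2-dimethyl-6-methylidenecyclohexyl]-6-[(2-methoxypropan-2-yl)peroxy]-2,6-dimethyl-10-methylidenedodec-2-enoate F6. Aqueous acetic acid then frees methyl (2E,6R)-6-hydroperoxy-12-[(1R)-1-hydroxy-2,2-dimethyl-6-methylidenecyclohexyl]-2,6-dimethyl-10-methylidenedodec-2-enoate F7. Amine-mediated (Et2NH, CF3CH2OH) intramolecular 6-exo oxa-Michael addition of the hydroperoxide comes back to the route at target 24. In this fallback C6 stays fixed, but C2 and C3 are set only by substrate control, so 24 must be separated from its C2/C3 diastereomers by HPLC.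

Step 4 (enzymatic desymmetrisation). The bulky peroxyketal ketone is an untested monooxygenase substrate, so both acceptance and ee are uncertain. Fallback: break the symmetry one step earlier and by reduction instead of oxygen insertion. Setting out from dienone 3, an ene-reductase of the Old Yellow Enzyme family reduces one of the two enantiotopic enone C=C bonds to (4S)-4-[(2-methoxypropan-2-yl)peroxy]-4-methylcyclohex-2-en-1-one F1. Buffered mCPBA then gives a substrate-controlled Baeyer–Villiger oxidation with migration of the vinyl carbon to the enol lactone (5S)-5-[(2-methoxypropan-2-yl)peroxy]-5-methyl-4,5-dihydrooxepin-2(3H)-one F2. Diimide (as in step 3) saturates the enol double bond and the sequence comes back to the route at lactone 5.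

Step 13 (stannylated allyllithium and epoxide opening). Mono tin–lithium exchange on 19 may be unselective, and the vinyl epoxide may open by SN2′. Fallback: use an oxygenated instead of a stannylated allyl anion and install tin afterwards. Setting out from epoxide 17, the dianion of 2-methylprop-2-en-1-ol, lithium 2-(lithiomethyl)prop-2-en-1-olate F3 (nBuLi, TMEDA), opens the epoxide to (1R)-1-[3-(hydroxymethyl)but-3-en-1-yl]-2,2-dimethyl-6-methylidenecyclohexan-1-ol F4. Selective mesylation of the primary allylic hydroxyl gives 2-{2-[(1R)-1-hydroxy-2,2-dimethyl-6-methylidenecyclohexyl]ethyl}prop-2-en-1-yl methanesulfonate F5. Substitution with Bu3SnLi (made as in step 12; SN2 and SN2′ give the same product) comes back to the route at stannane 21.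

**Further compounds**
F1 | step 4 | (4S)-4-[(2-methoxypropan-2-yl)peroxy]-4-methylcyclohex-2-en-1-one | O=C1C=C[C@@](C)(OOC(C)(C)OC)CC1
F2 | step 4 | (5S)-5-[(2-methoxypropan-2-yl)peroxy]-5-methyl-4,5-dihydrooxepin-2(3H)-one | O=C1CC[C@](C)(OOC(C)(C)OC)C=CO1
F3 | step 13 | lithium 2-(lithiomethyl)prop-2-en-1-olate | [Li]CC(=C)CO[Li]
F4 | step 13 | (1R)-1-[3-(hydroxymethyl)but-3-en-1-yl]-2,2-dimethyl-6-methylidenecyclohexan-1-ol | OCC(=C)CC[C@]1(O)C(=C)CCCC1(C)C
F5 | step 13 | 2-{2-[(1R)-1-hydroxy-2,2-dimethyl-6-methylidenecyclohexyl]ethyl}prop-2-en-1-yl methanesulfonate | CS(=O)(=O)OCC(=C)CC[C@]1(O)C(=C)CCCC1(C)C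
F6 | step 15 | methyl (2E,6R)-12-[(1R)-1-hydroxy-2,2-dimethyl-6-methylidenecyclohexyl]-6-[(2-methoxypropan-2-yl)peroxy]-2,6-dimethyl-10-methylidenedodec-2-enoate | COC(=O)/C(C)=C/CC[C@](C)(OOC(C)(C)OC)CCCC(=C)CC[C@]1(O)C(=C)CCCC1(C)C
F7 | step 15 | methyl (2E,6R)-6-hydroperoxy-12-[(1R)-1-hydroxy-2,2-dimethyl-6-methylidenecyclohexyl]-2,6-dimethyl-10-methylidenedodec-2-enoate | COC(=O)/C(C)=C/CC[C@](C)(OO)CCCC(=C)CC[C@]1(O)C(=C)CCCC1(C)C
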